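The data stem from a simulated flask on assumed constants; the scatter is artificial.

I am asked how much left-handed product stands at the end of three flasks that differ in their free catalyst, and which way that number moves.

common to all: left-handed substrate 20 mM; right-handed substrate 20 mM; impurity 1.3 mM
- birch: reagent 50 mM; free catalyst 1.3 mM; run made earlier
- cedar: reagent 50 mM; free catalyst 5.3 mM; run made earlier
- dawn: reagent 50.0 mM; free catalyst 1.0 mM; time 15 min
- winter: reagent 50.0 mM; free catalyst 2.0 mM; time 15 min
- spring: reagent 50.0 mM; free catalyst 4.0 mM; time 15 min

| run | time / min | left-handed product / % |
|---|---|---|
| birch | 0.667 | 30 |
| birch | 1.00 | 33 |
| birch | 2.00 | 38 |
| birch | 4.00 | 47 |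
| birch | 8.00 | 50 |
| cedar | 1.50 | 53 |
| cedar | 3.00 | 55 |
| cedar | 5.00 | 55 |
| cedar | 6.00 | 52 |
| cedar | 8.00 | 55 |

(scatter of a reading: 2 percentage points)

- free catalyst is single-handed; left-handed substrate and right-handed substrate are mirror images of each other, charged as a racemate, each of them at the stated concentration
- "hardly changes" means that all values lie within two and a half points (for a concentration: within two and a half percent of the largest)

1. amount of left-handed product at the end, in percent of the left-handed substrate and right-handed substrate together charged for dawn, winter, spring, in this order
2. how that number moves from the first to the last of them (falls, then rises / hardly changes / falls all the way / rises, then falls / rises all the way)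

Birch gives 1.00 and cedar 0.245 for the impurity charged over the free catalyst charged. For spring the same ratio is 0.325. I call this ratio the poison share, the fraction of the catalyst charge that the impurity can remove if it takes the catalyst one for one.

Something looks wrong at once. Birch has a share of 1.00, so its impurity can remove its whole catalyst, yet birch reads 50% at 8.00 min. Cedar has a share of 0.245 and reads just 55% at 8.00 min.

The share says where the catalyst ends, not what it does on the way. Birch already reads 30% at 0.667 min and gains just 20 percentage points more by 8.00 min, so its catalyst works while it is being lost. Cedar's readings stay within the scatter from 1.50 min, and its share is below one, so I take it that cedar does not stop for want of catalyst.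

Now the three flasks. Dawn has a share of 1.30, above one, so its impurity can remove its whole catalyst, and a fraction 23.1% of its impurity should stay. I expect dawn to stop near birch with substrate unused. Winter at 0.650 and spring at 0.325 keep catalyst, so there the share is a correction to the charge. I expect both to finish near cedar.

The forecast gives 50%, 52% and 54.5%, so rises all the way, holding that “active catalyst sends some right-handed substrate to left-handed product”.

The flasks give 48.5%, 60.2% and 57.0%, so rises, then falls.

    left-handed substrate ⇌ right-handed substrate (k = 0.210 /min)
    free catalyst + impurity → spent catalyst (k = 590 /M/min)
    reagent + free catalyst + left-handed substrate → free catalyst + left-handed product (k = 28000 /M²/min)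
    reagent + free catalyst + right-handed substrate → free catalyst + right-handed product (k = 11000 /M²/min)

Spring ends with spent catalyst at 32.5% of the catalyst charged, against a poison share of 0.325. Dawn keeps 23.1% of its impurity at 150 min, against the reckoned 23.1%. So spring keeps 67.5% of its free catalyst, yet it ends at 57.0%, below winter. The main reason for spring's figure is the conversion of right-handed substrate into right-handed product: the same spring run without that step gives 95.5% of left-handed product, 39 points more.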